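**Retrosynthetic overview**
- Target 23 ⇐ Heck reaction with methyl acrylate, then saponification, on 5-iodo-dihydrobenzofuran 19.
- The dihydrobenzofuran (the only ring built) ⇐ closed last at O1–C2 by acid-triggered MOM loss and SN1 O-cyclisation of syn-1,3-diol 17; the C3 centre steers C2 to trans.
- 17 ⇐ reductive auxiliary removal from aldol adduct 16; the key C2–C3 bond comes from an Evans boron aldol of arylacetyl oxazolidinone 12 with veratraldehyde 13.
- 12 ⇐ arylacetic acid 9 ⇐ o-vanillin 1 (iodination, O-demethylation, bis-MOM, Wittig/hydroboration/oxidation homologation).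

Assumption: the SMILES encodes the trans-(2R,3S) isomer (benzofuran numbering O1, C2 aryl, C3 CH2OH). Simple reagents are given by name and SMILES in the step lines and carry no compound number.

**Step 1**
Reactants: 1 o-vanillin (2-hydroxy-3-methoxybenzaldehyde)
Product: 2 2-hydroxy-5-iodo-3-methoxybenzaldehyde
Conditions: NIS (1.05 equiv), TsOH·H2O (10 mol%), MeCN, rt
Reagents that add atoms: N-iodosuccinimide, O=C1CCC(=O)N1I
Why: Electrophilic aromatic iodination goes para to the phenol OH (both ortho positions are blocked, and C5 is meta to CHO), as in the known 5-halogenation of o-vanillin.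

**Step 2**
Reactants: 2 2-hydroxy-5-iodo-3-methoxybenzaldehyde
Product: 3 2,3-dihydroxy-5-iodobenzaldehyde
Conditions: BBr3 (3 equiv), CH2Cl2, −78 °C → rt; H2O
Reagents that add atoms: none
Why: BBr3 Lewis-acid cleavage of the aryl methyl ether removes the only O-methyl group before the veratryl unit is introduced; aldehyde and aryl iodide are inert.

**Step 3**
Reactants: 3 2,3-dihydroxy-5-iodobenzaldehyde
Product: 4 5-iodo-2,3-bis(methoxymethoxy)benzaldehyde
Conditions: MOMCl (3 equiv), i-Pr2NEt (4 equiv), CH2Cl2, 0 °C → rt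
Reagents that add atoms: chloromethyl methyl ether, COCCl
Why: Williamson-type O-alkylation protects both phenols as MOM acetals, which survive all basic, hydridic and boron-mediated steps and are later removed with acid.

**Step 4**
Reactants: 4 5-iodo-2,3-bis(methoxymethoxy)benzaldehyde
Product: 5 1-ethenyl-5-iodo-2,3-bis(methoxymethoxy)benzene
Conditions: Ph3PCH3Br (1.3 equiv), KOt-Bu (1.25 equiv), THF, 0 °C; then 4, 0 °C → rt
Reagents that add atoms: methyltriphenylphosphonium bromide, C[P+](c1ccccc1)(c1ccccc1)c1ccccc1.[Br-]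
Why: Wittig methylenation of a non-enolisable aryl aldehyde; KOt-Bu instead of BuLi avoids iodine–lithium exchange.

**Step 5**
Reactants: 5 1-ethenyl-5-iodo-2,3-bis(methoxymethoxy)benzene
Product: 7 2-[5-iodo-2,3-bis(methoxymethoxy)phenyl]ethan-1-ol, via B-alkyl-9-BBN borane 6 (not isolated)
Conditions: 9-BBN (1.5 equiv), THF, 0 °C → rt; then 3 M NaOH, 30% H2O2, 0 °C → rt
Reagents that add atoms: hydrogen peroxide, OO; 9-borabicyclo[3.3.1]nonane, B1C2CCCC1CCC2 (boron and the cyclooctane ring stay only in 6)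
Why: Brown hydroboration–oxidation with bulky 9-BBN gives the anti-Markovnikov primary alcohol from the styrene; MOM ethers and ArI tolerate alkaline peroxide.

**Step 6**
Reactants: 7 2-[5-iodo-2,3-bis(methoxymethoxy)phenyl]ethan-1-ol
Product: 9 2-[5-iodo-2,3-bis(methoxymethoxy)phenyl]acetic acid, via arylacetaldehyde 8 (not isolated)
Conditions: TEMPO (7 mol%), NaClO2 (2 equiv), NaOCl (2 mol%), MeCN/phosphate buffer pH 6.7, 35 °C; Na2SO3 quench
Reagents that add atoms: sodium chlorite, [Na+].[O-]Cl=O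
Why: TEMPO/chlorite (Anelli–Zhao, Pinnick-type) oxidation takes electron-rich 2-arylethanols to arylacetic acids at near-neutral pH, which preserves the MOM acetals and limits ring chlorination.

**Step 7**
Reactants: 9 2-[5-iodo-2,3-bis(methoxymethoxy)phenyl]acetic acid; 10 (R)-4-benzyloxazolidin-2-one
Product: 12 (R)-4-benzyl-3-{2-[5-iodo-2,3-bis(methoxymethoxy)phenyl]acetyl}oxazolidin-2-one, via mixed pivalic anhydride 11 (not isolated)
Conditions: PivCl (1.1 equiv), Et3N (2.5 equiv), THF, −20 °C; then LiCl (1.2 equiv), 10 (1.05 equiv), −20 °C → rt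
Reagents that add atoms: pivaloyl chloride, CC(C)(C)C(=O)Cl (its atoms stay only in 11)
Why: N-acylation of the Evans auxiliary through the mixed anhydride occurs at the unhindered arylacetyl carbonyl, and the LiCl/Et3N variant needs no BuLi in the presence of ArI.

**Step 8**
Reactants: 12 (R)-4-benzyl-3-{2-[5-iodo-2,3-bis(methoxymethoxy)phenyl]acetyl}oxazolidin-2-one; 13 3,4-dimethoxybenzaldehyde (veratraldehyde)
Product: 16 (R)-4-benzyl-3-{(2R,3R)-3-(3,4-dimethoxyphenyl)-3-hydroxy-2-[5-iodo-2,3-bis(methoxymethoxy)phenyl]propanoyl}oxazolidin-2-one, via Z-boron enolate 14 (not isolated), via boron aldolate 15 (not isolated)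
Conditions: Bu2BOTf (1.2 equiv), i-Pr2NEt (1.4 equiv), CH2Cl2, −78 → 0 °C; 13 (1.3 equiv), −78 → 0 °C; pH 7 buffer, MeOH, 30% H2O2, 0 °C
Reagents that add atoms: dibutylboron triflate, CCCCB(CCCC)OS(=O)(=O)C(F)(F)F (boron and butyl groups stay only in 14 and 15)
Why: Evans syn-aldol: the Z-boron enolate reacts through a Zimmerman–Traxler chair on the face opposite the auxiliary benzyl group, giving the (2R,3R) syn adduct, whose α-carbon becomes C3 (S) of the target.

**Step 9**
Reactants: 16 the syn-aldol adduct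
Product: 17 (1R,2S)-1-(3,4-dimethoxyphenyl)-2-[5-iodo-2,3-bis(methoxymethoxy)phenyl]propane-1,3-diol
Conditions: LiBH4 (2.5 equiv), THF, 0 °C → rt; sat. NH4Cl
Reagents that add atoms: none
Why: Borohydride reductive cleavage of the N-acyl oxazolidinone at the exocyclic carbonyl gives the primary alcohol and returns the auxiliary, without touching either stereocentre, ArI or the MOM ethers.

**Step 10**
Reactants: 17 (1R,2S)-1-(3,4-dimethoxyphenyl)-2-[5-iodo-2,3-bis(methoxymethoxy)phenyl]propane-1,3-diol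
Product: 19 (2R,3S)-2-(3,4-dimethoxyphenyl)-3-(hydroxymethyl)-5-iodo-2,3-dihydro-1-benzofuran-7-ol, via catechol diol 18 (not isolated)
Conditions: HCl (1.25 M in MeOH), 0.02 M, rt → 40 °C
Reagents that add atoms: none
Why: Acetal methanolysis frees the catechol, and SN1 intramolecular etherification of the 3,4-dimethoxybenzyl cation by the ortho phenol closes the ring with the aryl group anti to the C3 CH2OH (reversible, so trans-(2R) is also the thermodynamic outcome), while C3 is untouched.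

**Step 11**
Reactants: 19 the 5-iodo-dihydrobenzofuran; 20 methyl acrylate
Product: 21 methyl (2E)-3-[(2R,3S)-2-(3,4-dimethoxyphenyl)-7-hydroxy-3-(hydroxymethyl)-2,3-dihydro-1-benzofuran-5-yl]prop-2-enoate
Conditions: Pd(OAc)2 (5 mol%), P(o-tol)3 (10 mol%), Et3N (3 equiv), 20 (3 equiv), DMF, 80 °C
Reagents that add atoms: none
Why: Mizoroki–Heck coupling of the aryl iodide tolerates the free phenol and alcohol and gives the E-cinnamate by syn-insertion/syn-β-hydride elimination.

**Step 12**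
Reactants: 21 the methyl cinnamate
Product: 23 (2E)-3-[(2R,3S)-2-(3,4-dimethoxyphenyl)-7-hydroxy-3-(hydroxymethyl)-2,3-dihydro-1-benzofuran-5-yl]prop-2-enoic acid, via dilithium salt 22 (not isolated)
Conditions: LiOH·H2O (5 equiv), THF/MeOH/H2O 3:1:1 (degassed), rt; then 1 M HCl to pH 3, 0 °C
Reagents that add atoms: lithium hydroxide, [Li+].[OH-]
Why: Saponification (BAc2 ester hydrolysis) of the methyl ester leaves the stereocentres, which have no acidifying neighbours, and the E-alkene unchanged.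

**Compound list**
1 | o-vanillin (2-hydroxy-3-methoxybenzaldehyde) | COc1cccc(C=O)c1O | starting material
2 | 2-hydroxy-5-iodo-3-methoxybenzaldehyde | O=Cc1cc(I)cc(OC)c1O | intermediate
3 | 2,3-dihydroxy-5-iodobenzaldehyde | O=Cc1cc(I)cc(O)c1O | intermediate
4 | 5-iodo-2,3-bis(methoxymethoxy)benzaldehyde | O=Cc1cc(I)cc(OCOC)c1OCOC | intermediate
5 | 1-ethenyl-5-iodo-2,3-bis(methoxymethoxy)benzene | C=Cc1cc(I)cc(OCOC)c1OCOC | intermediate
6 | 9-{2-[5-iodo-2,3-bis(methoxymethoxy)phenyl]ethyl}-9-borabicyclo[3.3.1]nonane | COCOc1cc(I)cc(CCB2C3CCCC2CCC3)c1OCOC | intermediate (not isolated)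
7 | 2-[5-iodo-2,3-bis(methoxymethoxy)phenyl]ethan-1-ol | OCCc1cc(I)cc(OCOC)c1OCOC | intermediate
8 | 2-[5-iodo-2,3-bis(methoxymethoxy)phenyl]acetaldehyde | O=CCc1cc(I)cc(OCOC)c1OCOC | intermediate (not isolated)
9 | 2-[5-iodo-2,3-bis(methoxymethoxy)phenyl]acetic acid | OC(=O)Cc1cc(I)cc(OCOC)c1OCOC | intermediate
10 | (R)-4-benzyloxazolidin-2-one | O=C1N[C@H](Cc2ccccc2)CO1 | starting material
11 | 2-[5-iodo-2,3-bis(methoxymethoxy)phenyl]acetic pivalic anhydride | CC(C)(C)C(=O)OC(=O)Cc1cc(I)cc(OCOC)c1OCOC | intermediate (not isolated)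
12 | (R)-4-benzyl-3-{2-[5-iodo-2,3-bis(methoxymethoxy)phenyl]acetyl}oxazolidin-2-one | O=C(Cc1cc(I)cc(OCOC)c1OCOC)N1[C@H](Cc2ccccc2)COC1=O | intermediate
13 | 3,4-dimethoxybenzaldehyde (veratraldehyde) | COc1ccc(C=O)cc1OC | starting material
14 | (R)-4-benzyl-3-{(Z)-1-[(dibutylboranyl)oxy]-2-[5-iodo-2,3-bis(methoxymethoxy)phenyl]ethenyl}oxazolidin-2-one | CCCCB(CCCC)O/C(=C\c1cc(I)cc(OCOC)c1OCOC)N1[C@H](Cc2ccccc2)COC1=O | intermediate (not isolated)
15 | O-dibutylboranyl aldolate of 16 | O=C(N1[C@H](Cc2ccccc2)COC1=O)[C@H](c1cc(I)cc(OCOC)c1OCOC)[C@@H](OB(CCCC)CCCC)c1ccc(OC)c(OC)c1 | intermediate (not isolated)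
16 | (R)-4-benzyl-3-{(2R,3R)-3-(3,4-dimethoxyphenyl)-3-hydroxy-2-[5-iodo-2,3-bis(methoxymethoxy)phenyl]propanoyl}oxazolidin-2-one | O=C(N1[C@H](Cc2ccccc2)COC1=O)[C@H](c1cc(I)cc(OCOC)c1OCOC)[C@@H](O)c1ccc(OC)c(OC)c1 | intermediate
17 | (1R,2S)-1-(3,4-dimethoxyphenyl)-2-[5-iodo-2,3-bis(methoxymethoxy)phenyl]propane-1,3-diol | OC[C@H](c1cc(I)cc(OCOC)c1OCOC)[C@@H](O)c1ccc(OC)c(OC)c1 | intermediate
18 | 3-[(1R,2S)-1-(3,4-dimethoxyphenyl)-1,3-dihydroxypropan-2-yl]-5-iodobenzene-1,2-diol | OC[C@H](c1cc(I)cc(O)c1O)[C@@H](O)c1ccc(OC)c(OC)c1 | intermediate (not isolated)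
19 | (2R,3S)-2-(3,4-dimethoxyphenyl)-3-(hydroxymethyl)-5-iodo-2,3-dihydro-1-benzofuran-7-ol | COc1ccc([C@@H]2Oc3c(O)cc(I)cc3[C@H]2CO)cc1OC | intermediate
20 | methyl acrylate | C=CC(=O)OC | starting material
21 | methyl (2E)-3-[(2R,3S)-2-(3,4-dimethoxyphenyl)-7-hydroxy-3-(hydroxymethyl)-2,3-dihydro-1-benzofuran-5-yl]prop-2-enoate | COc1ccc([C@@H]2Oc3c(O)cc(/C=C/C(=O)OC)cc3[C@H]2CO)cc1OC | intermediate
22 | dilithium (2E)-3-[(2R,3S)-2-(3,4-dimethoxyphenyl)-3-(hydroxymethyl)-7-oxido-2,3-dihydro-1-benzofuran-5-yl]prop-2-enoate | [Li+].[Li+].COc1ccc([C@@H]2Oc3c([O-])cc(/C=C/C(=O)[O-])cc3[C@H]2CO)cc1OC | intermediate (not isolated)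
23 | (2E)-3-[(2R,3S)-2-(3,4-dimethoxyphenyl)-7-hydroxy-3-(hydroxymethyl)-2,3-dihydro-1-benzofuran-5-yl]prop-2-enoic acid | COc1ccc([C@@H]2Oc3c(O)cc(/C=C/C(=O)O)cc3[C@H]2CO)cc1OC | target

**Totals**
Total step count: 12. Longest linear sequence: 12 steps (1 → 23); compounds 10, 13 and 20 are bought.

**Three steps most likely to fail**

Step 10 (one-pot MOM removal and cyclisation). The risks are benzylic methyl ether or stilbene by-products and an incomplete trans preference. The fallback sets out from 17 and separates deprotection from ring closure. TMSOTf/2,2′-bipyridyl in CH2Cl2 at 0 °C exchanges both aryl MOM ethers for silyl ethers without protic acid and silylates both alcohols, giving (1R,2S)-1-(3,4-dimethoxyphenyl)-2-[5-iodo-2,3-bis(trimethylsilyloxy)phenyl]-1,3-bis(trimethylsilyloxy)propane F1. Aqueous work-up (water, then citric acid/MeOH) strips the silyl groups and the catechol diol 18 is isolated. It is then cyclised on its own with catalytic PPTS or Amberlyst-15 in CH2Cl2, where there is no nucleophilic solvent and any cis isomer can equilibrate to trans. The fallback comes back to the route at 19.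

Step 9 (auxiliary removal). The risks are retro-aldol of the α-aryl-β-aryl-β-hydroxy imide and attack at the ring carbonyl. The fallback sets out from 16. The carbinol is first capped with TBSOTf/2,6-lutidine (CH2Cl2, −78 °C) to give (R)-4-benzyl-3-{(2R,3R)-3-(tert-butyldimethylsilyloxy)-3-(3,4-dimethoxyphenyl)-2-[5-iodo-2,3-bis(methoxymethoxy)phenyl]propanoyl}oxazolidin-2-one F2, which can no longer fragment. LiBH4 in THF then gives (2S,3R)-3-(tert-butyldimethylsilyloxy)-3-(3,4-dimethoxyphenyl)-2-[5-iodo-2,3-bis(methoxymethoxy)phenyl]propan-1-ol F3. Under the methanolic HCl of step 10, F3 loses the silyl and MOM groups and cyclises, so the fallback comes back at 19.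

Step 6 (oxidation to the arylacetic acid). The risks are ring chlorination or iodide oxidation by hypochlorite and degradation of the arylacetaldehyde. The fallback sets out from 4 and replaces steps 4–6 by a different homologation. Van Leusen reductive cyanation (TosMIC, KOt-Bu, DME, −40 °C; then MeOH, reflux) gives 2-[5-iodo-2,3-bis(methoxymethoxy)phenyl]acetonitrile F4. Hydrolysis (KOH, EtOH/H2O, reflux; cold citric acid work-up) gives the acid, and the fallback comes back at 9.

**Further compounds**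
F1 | step 10 | (1R,2S)-1-(3,4-dimethoxyphenyl)-2-[5-iodo-2,3-bis(trimethylsilyloxy)phenyl]-1,3-bis(trimethylsilyloxy)propane | C[Si](C)(C)OC[C@H](c1cc(I)cc(O[Si](C)(C)C)c1O[Si](C)(C)C)[C@@H](O[Si](C)(C)C)c1ccc(OC)c(OC)c1
F2 | step 9 | (R)-4-benzyl-3-{(2R,3R)-3-(tert-butyldimethylsilyloxy)-3-(3,4-dimethoxyphenyl)-2-[5-iodo-2,3-bis(methoxymethoxy)phenyl]propanoyl}oxazolidin-2-one | O=C(N1[C@H](Cc2ccccc2)COC1=O)[C@H](c1cc(I)cc(OCOC)c1OCOC)[C@@H](O[Si](C)(C)C(C)(C)C)c1ccc(OC)c(OC)c1
F3 | step 9 | (2S,3R)-3-(tert-butyldimethylsilyloxy)-3-(3,4-dimethoxyphenyl)-2-[5-iodo-2,3-bis(methoxymethoxy)phenyl]propan-1-ol | OC[C@H](c1cc(I)cc(OCOC)c1OCOC)[C@@H](O[Si](C)(C)C(C)(C)C)c1ccc(OC)c(OC)c1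
F4 | step 6 | 2-[5-iodo-2,3-bis(methoxymethoxy)phenyl]acetonitrile | N#CCc1cc(I)cc(OCOC)c1OCOC
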